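**Remark (assumption).** Compound 1 is taken as the commercial L‑tartrate‑derived ditosylate (it stems from diethyl L‑tartrate by acetonide formation, ester reduction and tosylation). Carbons are numbered along the acid chain from C1 (CO2H) to C24, and the terminal CH2 of the butenyl arm that is lost in step 8 is written C2'.

## Structural features

The target is a linear C24 carboxylic acid in which a 1,2‑dioxane (ring B: O–O and C3–C6) carries the CH2CO2H arm at C3 and is bonded through C6–C7 directly to a 2,5‑disubstituted oxolane (ring A: C7–C10, oxygen bridging C7 and C10). C10 carries a C14 chain with a (17Z,19E)‑diene and a terminal C23=C24 vinyl group. The four stereocentres are (3R,6R,7S,10R): C6 and C7 are contiguous and erythro, C3/C6 are trans (diequatorial) across ring B, and C7/C10 are trans across ring A. The fragile elements are the O–O bond (phosphines, low‑valent metals, strong base through Kornblum–DeLaMare cleavage or retro‑addition), the Z,E‑diene (acid, isomerisation), and, on the way, any 6‑hydroxy‑2‑enoate, which closes 5‑exo to an oxolane once its alkoxide forms. The real difficulty is the secondary–secondary dialkyl peroxide: the C6–O bond must be made with defined configuration at a hindered carbon next to ring A, and C3 must be set relative to it. A second difficulty is the order of events, because a terminal vinyl group and a diene must coexist with an arm that is best made by olefin metathesis. The feature exploited is a hidden C2 axis through the midpoint of C6–C7: outwards on either side lie an oxygen‑bearing carbon (C6, C7), two methylenes (C4–C5, C8–C9) and a further functionalised carbon (C3, C10). With C6 taken in its epimeric (S) form, C3–C11 plus one methylene that is later expelled as ethene are exactly (5S,6S)‑deca‑1,9‑diene‑5,6‑diol, a tartrate‑derived C4 bis‑epoxide with an allyl group added at each end; strictly, the symmetric unit therefore supplies C3–C11, while C1 and C2 come from an acrylate. The threo diol is the correct input because C7 is kept and C6 is inverted once when the peroxide oxygen arrives.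

## Logic of the disconnections

25 to 24: no skeletal bond is cut; only the acid is masked as its methyl ester. The ester is needed because a carboxylate would not accept a peroxide in conjugate fashion. The forward step must hydrolyse the ester without breaking the O–O bond or opening ring B by retro‑addition.

24 to 22 (through 23): the O–C3 bond of ring B is cut (retro peroxy‑Michael), then the O–C6 bond (retro SN2), so the whole O–O unit is removed and traced to H2O2. The peroxide is the most fragile group and is therefore installed last. C3 becomes an sp2 carbon of an E‑enoate and C6 an (S)‑carbinol, activated in 22 and free in 21. The forward step must invert C6 cleanly at a hindered centre and then close 6‑exo with the C3 arm trans to the C6 substituent.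

21 and 20 to 15 plus 18: the C17=C18 bond is cut. A Z‑alkene conjugated to an E‑alkene is best made from a non‑stabilised ylide and an E‑enal, and the cut removes the C18–C24 unsaturation as one small piece. The ylide must sit on the large fragment, because the enoate has to exist before any second terminal alkene enters the molecule. The forward step must be Z‑selective and must tolerate the enoate.

18 to 16 plus 17: the C19=C20 bond is cut, a two‑carbon homologation of a commercial aldehyde. The demand is E selectivity.

15 to 14, and 14 to 12 plus 13: first the C17–P bond (functional‑group change to a chloride), then the C2=C3 bond by retro cross‑metathesis. The C1–C2 unit comes from 13 and C2' leaves as ethene. This reduces the arm to a plain terminal alkene, but requires that this alkene be the only one present when the metathesis is run.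

12 to 9 plus 10 (through 11): the C11–C12 bond is cut, an sp3–sp3 coupling. The chloride terminus of 10 is a latent phosphonium salt, so no hydroxyl protection is needed on this chain. The forward step needs a primary triflate next to ring A that couples faster than it decomposes, and magnesium insertion at C–Br only.

9 to 8 and 8 to 7: the O–C10 bond of ring A and the C11–O bond are cut together (retro oxidative cyclisation). Ring A and the C10 stereocentre disappear and both ends become identical butenyl arms. The forward step must give the trans ring and must involve O7 only, which is why O6 is silylated.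

7 to 6: the O–Si bond is cut. Because 6 has a C2 axis, either hydroxyl gives the same monoether, so the only demand is to stop after one silylation.

6 to 3 plus two molecules of 4 (through 5): the C4–C5 and C8–C9 bonds are cut, each β to a carbinol carbon. This exposes a four‑carbon core whose two stereocentres are bought from tartaric acid. The demand is attack at the terminal carbon of each oxirane, twice.

3 to 2 and 2 to 1: the two epoxide C–O bonds (retro 3‑exo‑tet closures) and then the acetonide are disconnected, arriving at a commercial chiral‑pool building block. The demand is only that the carbinol C–O bonds stay intact.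

## Other disconnections considered

**Alternative 1:** The O–C6 bond of ring B and the O–C10 bond of ring A are cut in one retrosynthetic operation. The precursor is an open‑chain C3 hydroperoxide with a trans C6–C7 epoxide and a C10 mesylate, A2.
- Forward step: one equivalent of base (KOH or Cs2CO3) forms the peroxy anion, which opens the epoxide at C6 (6‑exo, inversion); the C7 alkoxide set free displaces the mesylate (5‑exo‑tet, inversion) to give the bis‑silyl ether A1.
- In its favour: the hindered C6–O(peroxide) bond is made intramolecularly and irreversibly. On this point it is better than the chosen plan, which relies on an intermolecular displacement at C6 and on a reversible conjugate addition for C3. Both rings also close in one operation.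
- Against it: A2 needs four stereocentres installed independently on an open chain (a trans epoxide on an isolated alkene and two remote carbinols, one of them itself converted stereospecifically into a hydroperoxide). A free OOH must be carried past an epoxide and a mesylate. A1 still lacks the acid oxidation state at C1 and the entire C18–C24 triene, so oxidations and a Z‑selective olefination would have to be done with the peroxide in place.
- Comparison: mechanistically the cascade is the more secure way to fix C6. Structurally the chosen plan is safer because the peroxide is made last. In step count the chosen plan should be clearly shorter, since two stereocentres come from the chiral pool and the other two from substrate control.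

**Alternative 2:** The O–C7 bond of ring A and the C6–O bond are cut together. The precursor is an open‑chain (10R)‑hydroxy pentaenoate with an E C6=C7 alkene, A4.
- Forward step: Re2O7 (heptavalent rhenium) buffered with 2,6‑lutidine forms the perrhenate ester of the C10 alcohol, which adds two oxygens syn across the alkene to give the trans oxolane with a threo (6S) hydroxyl, A3.
- In its favour: A3 is the same compound as 21 of the chosen route. It is reached with one resident stereocentre relaying to C7 and C6, without a protecting group on O6 and without the triflate coupling. In step economy this is potentially the equal or the better of the chosen plan, and its trans‑ring control is equal. The endgame is identical.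
- Against it: five alkenes, including the Z,E‑diene and an enoate, are exposed to a strongly Lewis acidic oxo‑metal reagent. A 1,2‑disubstituted alkene is a less willing partner in this cyclisation than a trisubstituted one. The C6 hydroxyl is created next to the enoate under conditions that may trigger 5‑exo oxa‑Michael closure. The C10 carbinol and the E‑alkene must still be made by asymmetric synthesis.
- Comparison: the chosen plan performs its hydroxyl‑directed cyclisation when only two alkenes are present and takes C6/C7 from tartaric acid, so it is safer on chemoselectivity and absolute configuration, at the price of more linear steps.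

**Alternative 3:** The O–C10 and C10–C11 bonds are cut. The precursor is a diazoketone with an allyl ether on O7, A6.
- Forward step: Cu(acac)2 (divalent copper) generates a carbenoid at C10, which is captured by the ether oxygen to give a five‑membered oxonium ylide; a [2,3] shift moves the allyl group to C10 and gives the trans oxolan‑3‑one A5.
- In its favour: ring A, the C10 stereocentre and the C10–C11 bond are formed in one catalytic step, with trans selectivity that should equal that of the cobalt cyclisation. The allyl group is a carbon handle that could be extended by metathesis instead of a triflate coupling, which is arguably better.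
- Against it: the C9 ketone is surplus oxidation and costs two or three steps to remove. A6 needs diazomethane or a diazo‑transfer sequence. The C6/C7 diol must be differentiated as two different ethers without help from symmetry. A5 still lacks C1–C2, so an oxidation and an olefination must be added before the same H2O2 inversion at C6.
- Comparison: the chosen plan reaches the same trans ring from a symmetric diol in one redox‑economical step and is shorter; the alternative offers no gain in the difficult peroxide endgame.

Key step: step 3

## Route

**Step 1**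
Reactants: 1 [(4S,5S)-2,2-dimethyl-1,3-dioxolane-4,5-diyl]bis(methylene) bis(4-methylbenzenesulfonate)
Product: 2 (2S,3S)-2,3-dihydroxybutane-1,4-diyl bis(4-methylbenzenesulfonate)
Conditions: TsOH·H2O (cat.), EtOH/H2O 95:5, reflux
Reagents that add atoms: none
Why: Acid‑catalysed acetal hydrolysis frees the 2,3‑diol; the primary tosylates, deactivated by the β‑oxygens, should survive and no stereocentre is touched.

**Step 2**
Reactants: 2 (2S,3S)-2,3-dihydroxybutane-1,4-diyl bis(4-methylbenzenesulfonate)
Product: 3 (2S,3S)-1,2:3,4-diepoxybutane
Conditions: NaH (2.1 equiv), THF, 0 °C to rt; filtered under argon and used as an assayed THF solution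
Reagents that add atoms: none
Why: Double intramolecular Williamson etherification (3‑exo‑tet): each alkoxide displaces the neighbouring primary tosylate, so the C–O bonds at the stereocentres are never broken and the (S,S) configuration is kept. Keeping 3 in solution avoids concentrating a volatile bis‑alkylating agent.

**Step 3**
Reactants: 3 (2S,3S)-1,2:3,4-diepoxybutane; 4 allylmagnesium bromide
Product: 6 (5S,6S)-deca-1,9-diene-5,6-diol, via mono-opened epoxy alkoxide 5 (not isolated)
Conditions: 4 (2.6 equiv), CuI (10 mol%), THF/Et2O, −40 to 0 °C; aq. NH4Cl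
Reagents that add atoms: none
Why: Transmetalation of 4 to CuI gives an allylcopper species of monovalent copper that attacks the unsubstituted CH2 terminus of an oxirane in SN2 fashion (formally oxidative addition to trivalent copper, then reductive elimination), so the C4–C5 bond forms first (alkoxide 5) and the C8–C9 bond second. The closest known reaction type is the copper‑catalysed opening of terminal epoxides by Grignard reagents, which is established on this diepoxide with aryl, vinyl and alkyl Grignard reagents. No ring is closed and no stereocentre is created: the C6–O and C7–O bonds are never broken, so both carbinol carbons keep the (S) configuration inherited from L‑tartaric acid. The only selectivity needed is regioselectivity, terminal against internal attack, and it is secured by the steric bias of the monosubstituted oxiranes together with the soft organocopper nucleophile. Copper catalysis and low temperature should also hold back opening by bromide to bromohydrins and attack of alkoxide 5 on a second epoxide. Because two identical nucleophiles add to two homotopic termini, the product is C2‑symmetric, which makes the later monoprotection a desymmetrisation without a selectivity problem.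

**Step 4**
Reactants: 6 (5S,6S)-deca-1,9-diene-5,6-diol
Product: 7 (5S,6S)-6-(tert-butyldimethylsilyloxy)deca-1,9-dien-5-ol
Conditions: TBSCl (1.0 equiv), imidazole (2 equiv), CH2Cl2, 0 °C
Reagents that add atoms: tert-butyldimethylsilyl chloride, CC(C)(C)[Si](C)(C)Cl
Why: Silyl ether formation; the two hydroxyls are homotopic, so a single monoether results whichever reacts, and the bulky silyl group should slow silylation of the vicinal hydroxyl. Silyl migration between O6 and O7 is degenerate, and unreacted 6 can be recycled.

**Step 5**
Reactants: 7 (5S,6S)-6-(tert-butyldimethylsilyloxy)deca-1,9-dien-5-ol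
Product: 8 [(2S,5S)-5-[(1S)-1-(tert-butyldimethylsilyloxy)pent-4-enyl]oxolan-2-yl]methanol
Conditions: Co(modp)2 [divalent cobalt; modp = 5,5-dimethyl-1-(morpholin-4-yl)hexane-1,2,4-trionate] (15 mol%), t-BuOOH (10 mol%), O2 (1 atm), i-PrOH, 4 Å sieves, 55 °C
Reagents that add atoms: dioxygen, O=O
Why: Mukaiyama aerobic oxidative cyclisation of a 4‑pentenol: the trivalent cobalt alkoxide of O7 adds 5‑exo to C10=C11, and the C11 radical is trapped by O2 and reduced to the primary alcohol. C10 is set trans to C7 through a transition state with the C7 side chain pseudo‑equatorial. The silylated O6 cannot cyclise, so the other butenyl arm is left untouched (unprotected 6 would close twice).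

**Step 6**
Reactants: 8 [(2S,5S)-5-[(1S)-1-(tert-butyldimethylsilyloxy)pent-4-enyl]oxolan-2-yl]methanol
Product: 9 [(2S,5S)-5-[(1S)-1-(tert-butyldimethylsilyloxy)pent-4-enyl]oxolan-2-yl]methyl trifluoromethanesulfonate
Conditions: Tf2O (1.2 equiv), 2,6-lutidine (1.5 equiv), CH2Cl2, −78 °C; used crude at once
Reagents that add atoms: trifluoromethanesulfonic anhydride, O=S(=O)(OS(=O)(=O)C(F)(F)F)C(F)(F)F
Why: O‑sulfonylation of the primary alcohol; the β‑oxygen of ring A retards ionisation, so the triflate should be stable enough for a cold work‑up and immediate use.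

**Step 7**
Reactants: 9 [(2S,5S)-5-[(1S)-1-(tert-butyldimethylsilyloxy)pent-4-enyl]oxolan-2-yl]methyl trifluoromethanesulfonate; 10 1-bromo-6-chlorohexane
Product: 12 (2S,5R)-2-[(1S)-1-(tert-butyldimethylsilyloxy)pent-4-enyl]-5-(7-chloroheptyl)oxolane, via (6-chlorohexyl)magnesium bromide 11 (not isolated)
Conditions: 10, Mg, THF, rt; then 9, CuI (10 mol%), THF/Et2O, −40 to 0 °C
Reagents that add atoms: none
Why: Magnesium inserts into the C–Br bond only, and the copper‑catalysed sp3–sp3 coupling of a primary triflate with an alkyl Grignard reagent forms C11–C12. The C–Cl bond, silyl ether and alkene are inert at this temperature and C10 is not involved.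

**Step 8**
Reactants: 12 (2S,5R)-2-[(1S)-1-(tert-butyldimethylsilyloxy)pent-4-enyl]-5-(7-chloroheptyl)oxolane; 13 methyl acrylate
Product: 14 methyl (2E,6S)-6-(tert-butyldimethylsilyloxy)-6-[(2S,5R)-5-(7-chloroheptyl)oxolan-2-yl]hex-2-enoate
Conditions: 13 (5 equiv), second-generation Grubbs catalyst RuCl2(=CHPh)(H2IMes)(PCy3) (5 mol%), CH2Cl2, 40 °C
Reagents that add atoms: none
Why: Olefin cross‑metathesis of a terminal alkene with an electron‑poor acrylate should be selective for the cross product and for the E‑enoate. The C3 alkene is the only alkene in 12, which is why this step precedes the introduction of the diene and the C23 vinyl group.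

**Step 9**
Reactants: 14 methyl (2E,6S)-6-(tert-butyldimethylsilyloxy)-6-[(2S,5R)-5-(7-chloroheptyl)oxolan-2-yl]hex-2-enoate
Product: 15 triphenyl{7-[(2R,5S)-5-[(1S,4E)-1-(tert-butyldimethylsilyloxy)-6-methoxy-6-oxohex-4-enyl]oxolan-2-yl]heptyl}phosphonium iodide
Conditions: NaI (3 equiv), PPh3 (2 equiv), MeCN, reflux
Reagents that add atoms: triphenylphosphine, c1ccc(cc1)P(c1ccccc1)c1ccccc1; sodium iodide, [Na+].[I-]
Why: Finkelstein exchange of the primary chloride for iodide in the flask, followed by SN2 quaternisation of PPh3. The β‑substituted enoate and the silyl ether should be inert to these neutral conditions.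

**Step 10**
Reactants: 16 pent-4-enal; 17 (triphenylphosphoranylidene)acetaldehyde
Product: 18 (2E)-hepta-2,6-dienal
Conditions: toluene, 80 °C
Reagents that add atoms: none
Why: Wittig reaction with a stabilised formylmethylene ylide, which gives the E‑enal; a slight excess of 16 should limit a second homologation.

**Step 11**
Reactants: 15 triphenyl{7-[(2R,5S)-5-[(1S,4E)-1-(tert-butyldimethylsilyloxy)-6-methoxy-6-oxohex-4-enyl]oxolan-2-yl]heptyl}phosphonium iodide; 18 (2E)-hepta-2,6-dienal
Product: 20 methyl (2E,6S)-6-(tert-butyldimethylsilyloxy)-6-[(2S,5R)-5-[(7Z,9E)-tetradeca-7,9,13-trienyl]oxolan-2-yl]hex-2-enoate, via C17 phosphonium ylide 19 (not isolated)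
Conditions: NaN(SiMe3)2 (0.95 equiv), THF, −78 °C; then 18, −78 to 0 °C
Reagents that add atoms: none
Why: Wittig reaction of a non‑stabilised ylide under lithium‑free conditions: kinetically controlled formation of the cis‑oxaphosphetane gives the Z C17=C18 bond, while the E geometry of C19=C20 is carried in with 18. The phosphonium α‑proton is far more acidic than any enoate proton, and a slight deficit of base with immediate addition of the aldehyde at −78 °C should keep the ylide from adding to the enoate.

**Step 12**
Reactants: 20 methyl (2E,6S)-6-(tert-butyldimethylsilyloxy)-6-[(2S,5R)-5-[(7Z,9E)-tetradeca-7,9,13-trienyl]oxolan-2-yl]hex-2-enoate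
Product: 21 methyl (2E,6S)-6-hydroxy-6-[(2S,5R)-5-[(7Z,9E)-tetradeca-7,9,13-trienyl]oxolan-2-yl]hex-2-enoate
Conditions: HF·pyridine, pyridine, THF, 0 °C to rt
Reagents that add atoms: none
Why: Si–O cleavage by fluoride under buffered acidic conditions. A basic fluoride source is avoided because the C6 alkoxide would close 5‑exo onto the enoate (oxa‑Michael addition).

**Step 13**
Reactants: 21 methyl (2E,6S)-6-hydroxy-6-[(2S,5R)-5-[(7Z,9E)-tetradeca-7,9,13-trienyl]oxolan-2-yl]hex-2-enoate
Product: 22 methyl (2E,6S)-6-[(2S,5R)-5-[(7Z,9E)-tetradeca-7,9,13-trienyl]oxolan-2-yl]-6-(trifluoromethanesulfonyloxy)hex-2-enoate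
Conditions: Tf2O (1.2 equiv), 2,6-lutidine (2 equiv), CH2Cl2, −78 °C; cold work-up, used at once
Reagents that add atoms: trifluoromethanesulfonic anhydride, O=S(=O)(OS(=O)(=O)C(F)(F)F)C(F)(F)F
Why: O‑sulfonylation with retention at C6 gives a leaving group reactive enough for substitution at a hindered carbon, while the adjacent ring A oxygen disfavours ionisation, as in carbohydrate triflates.

**Step 14**
Reactants: 22 methyl (2E,6S)-6-[(2S,5R)-5-[(7Z,9E)-tetradeca-7,9,13-trienyl]oxolan-2-yl]-6-(trifluoromethanesulfonyloxy)hex-2-enoate
Product: 24 methyl 2-[(3R,6R)-6-[(2S,5R)-5-[(7Z,9E)-tetradeca-7,9,13-trienyl]oxolan-2-yl]-1,2-dioxan-3-yl]acetate, via C6 hydroperoxide 23 (not isolated)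
Conditions: H2O2·urea (10 equiv), Cs2CO3 (1.5 equiv), THF/DMF, −20 to 0 °C; then Et2NH (0.3 equiv), CF3CH2OH, rt
Reagents that add atoms: hydrogen peroxide (as its urea adduct), OO
Why: SN2 displacement of a secondary sulfonate by hydroperoxide anion, an α‑effect nucleophile of low basicity, inverts C6 to R and gives 23, whose peroxy anion then adds 6‑exo‑trig to the enoate (intramolecular peroxy‑Michael addition). C3 is set by a chair‑like transition state with the C6 substituent and the CH2CO2Me arm both equatorial, and the reversibility of the addition under amine base should let the mixture settle on the 3,6‑trans isomer.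

**Step 15**
Reactants: 24 methyl 2-[(3R,6R)-6-[(2S,5R)-5-[(7Z,9E)-tetradeca-7,9,13-trienyl]oxolan-2-yl]-1,2-dioxan-3-yl]acetate
Product: 25 2-[(3R,6R)-6-[(2S,5R)-5-[(7Z,9E)-tetradeca-7,9,13-trienyl]oxolan-2-yl]-1,2-dioxan-3-yl]acetic acid
Conditions: LiOH·H2O (3 equiv), THF/H2O 3:1, 0 °C to rt; then 0.5 M HCl to pH 4 at 0 °C
Reagents that add atoms: lithium hydroxide, [Li+].[OH-]
Why: Ester saponification, a hydrolysis that is established for 1,2‑dioxan‑3‑ylacetic esters. Should retro‑addition intervene, the ring is expected to re‑close to the same diequatorial isomer.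

## Compound list

1 | [(4S,5S)-2,2-dimethyl-1,3-dioxolane-4,5-diyl]bis(methylene) bis(4-methylbenzenesulfonate) [(−)-1,4-di-O-tosyl-2,3-O-isopropylidene-L-threitol] | CC1(C)O[C@@H](COS(=O)(=O)c2ccc(C)cc2)[C@H](COS(=O)(=O)c2ccc(C)cc2)O1 | starting material
2 | (2S,3S)-2,3-dihydroxybutane-1,4-diyl bis(4-methylbenzenesulfonate) [L-threitol 1,4-ditosylate] | Cc1ccc(cc1)S(=O)(=O)OC[C@H](O)[C@@H](O)COS(=O)(=O)c1ccc(C)cc1 | intermediate
3 | (2S,3S)-1,2:3,4-diepoxybutane | C1O[C@@H]1[C@@H]1CO1 | intermediate
4 | allylmagnesium bromide | C=CC[Mg]Br | starting material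
5 | bromomagnesium (1S)-1-[(2S)-oxiran-2-yl]pent-4-en-1-olate | C=CCC[C@H](O[Mg]Br)[C@@H]1CO1 | intermediate (not isolated)
6 | (5S,6S)-deca-1,9-diene-5,6-diol | C=CCC[C@H](O)[C@@H](O)CCC=C | intermediate
7 | (5S,6S)-6-(tert-butyldimethylsilyloxy)deca-1,9-dien-5-ol | C=CCC[C@H](O)[C@@H](O[Si](C)(C)C(C)(C)C)CCC=C | intermediate
8 | [(2S,5S)-5-[(1S)-1-(tert-butyldimethylsilyloxy)pent-4-enyl]oxolan-2-yl]methanol | OC[C@@H]1CC[C@@H]([C@@H](O[Si](C)(C)C(C)(C)C)CCC=C)O1 | intermediate
9 | [(2S,5S)-5-[(1S)-1-(tert-butyldimethylsilyloxy)pent-4-enyl]oxolan-2-yl]methyl trifluoromethanesulfonate | FC(F)(F)S(=O)(=O)OC[C@@H]1CC[C@@H]([C@@H](O[Si](C)(C)C(C)(C)C)CCC=C)O1 | intermediate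
10 | 1-bromo-6-chlorohexane | ClCCCCCCBr | starting material
11 | (6-chlorohexyl)magnesium bromide | ClCCCCCC[Mg]Br | intermediate (not isolated)
12 | (2S,5R)-2-[(1S)-1-(tert-butyldimethylsilyloxy)pent-4-enyl]-5-(7-chloroheptyl)oxolane | ClCCCCCCC[C@@H]1CC[C@@H]([C@@H](O[Si](C)(C)C(C)(C)C)CCC=C)O1 | intermediate
13 | methyl acrylate | C=CC(=O)OC | starting material
14 | methyl (2E,6S)-6-(tert-butyldimethylsilyloxy)-6-[(2S,5R)-5-(7-chloroheptyl)oxolan-2-yl]hex-2-enoate | ClCCCCCCC[C@@H]1CC[C@@H]([C@@H](O[Si](C)(C)C(C)(C)C)CC/C=C/C(=O)OC)O1 | intermediate
15 | triphenyl{7-[(2R,5S)-5-[(1S,4E)-1-(tert-butyldimethylsilyloxy)-6-methoxy-6-oxohex-4-enyl]oxolan-2-yl]heptyl}phosphonium iodide | [I-].c1ccc(cc1)[P+](c1ccccc1)(c1ccccc1)CCCCCCC[C@@H]1CC[C@@H]([C@@H](O[Si](C)(C)C(C)(C)C)CC/C=C/C(=O)OC)O1 | intermediate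
16 | pent-4-enal | C=CCCC=O | starting material
17 | (triphenylphosphoranylidene)acetaldehyde | O=CC=P(c1ccccc1)(c1ccccc1)c1ccccc1 | starting material
18 | (2E)-hepta-2,6-dienal | C=CCC/C=C/C=O | intermediate
19 | methyl (2E,6S)-6-(tert-butyldimethylsilyloxy)-6-[(2S,5R)-5-[7-(triphenyl-λ5-phosphanylidene)heptyl]oxolan-2-yl]hex-2-enoate | c1ccc(cc1)P(=CCCCCCC[C@@H]1CC[C@@H]([C@@H](O[Si](C)(C)C(C)(C)C)CC/C=C/C(=O)OC)O1)(c1ccccc1)c1ccccc1 | intermediate (not isolated)
20 | methyl (2E,6S)-6-(tert-butyldimethylsilyloxy)-6-[(2S,5R)-5-[(7Z,9E)-tetradeca-7,9,13-trienyl]oxolan-2-yl]hex-2-enoate | C=CCC/C=C/C=C\CCCCCC[C@@H]1CC[C@@H]([C@@H](O[Si](C)(C)C(C)(C)C)CC/C=C/C(=O)OC)O1 | intermediate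
21 | methyl (2E,6S)-6-hydroxy-6-[(2S,5R)-5-[(7Z,9E)-tetradeca-7,9,13-trienyl]oxolan-2-yl]hex-2-enoate | C=CCC/C=C/C=C\CCCCCC[C@@H]1CC[C@@H]([C@@H](O)CC/C=C/C(=O)OC)O1 | intermediate
22 | methyl (2E,6S)-6-[(2S,5R)-5-[(7Z,9E)-tetradeca-7,9,13-trienyl]oxolan-2-yl]-6-(trifluoromethanesulfonyloxy)hex-2-enoate | C=CCC/C=C/C=C\CCCCCC[C@@H]1CC[C@@H]([C@@H](OS(=O)(=O)C(F)(F)F)CC/C=C/C(=O)OC)O1 | intermediate
23 | methyl (2E,6R)-6-hydroperoxy-6-[(2S,5R)-5-[(7Z,9E)-tetradeca-7,9,13-trienyl]oxolan-2-yl]hex-2-enoate | C=CCC/C=C/C=C\CCCCCC[C@@H]1CC[C@@H]([C@H](OO)CC/C=C/C(=O)OC)O1 | intermediate (not isolated)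
24 | methyl 2-[(3R,6R)-6-[(2S,5R)-5-[(7Z,9E)-tetradeca-7,9,13-trienyl]oxolan-2-yl]-1,2-dioxan-3-yl]acetate | C=CCC/C=C/C=C\CCCCCC[C@@H]1CC[C@@H]([C@H]2CC[C@H](CC(=O)OC)OO2)O1 | intermediate
25 | 2-[(3R,6R)-6-[(2S,5R)-5-[(7Z,9E)-tetradeca-7,9,13-trienyl]oxolan-2-yl]-1,2-dioxan-3-yl]acetic acid | C=CCC/C=C/C=C\CCCCCC[C@@H]1CC[C@@H]([C@H]2CC[C@H](CC(=O)O)OO2)O1 | target

## Step count and least certain steps

Total step count: 15. Longest linear sequence: 14 steps (steps 1–9 and 11–15, from 1 to 25); step 10 is a one‑step side branch.

**Step 14 (peroxide installation and ring B closure).** The most likely failure is loss of the triflate by pathways other than SN2: E2 elimination, participation of the ring A oxygen with ring expansion, or nucleophilic epoxidation of the enoate by hydroperoxide anion (Weitz–Scheffer type). Incomplete trans selectivity in the conjugate addition is a further risk. The cause is that C6 is a hindered secondary carbon flanked by an oxygenated carbon, and free HOO− is both nucleophile and oxidant. Fallback, from 22 and returning at 23: 22 would be alkylated with the anion of a masked hydroperoxide, 2‑methoxypropan‑2‑yl hydroperoxide (CsOH·H2O, DMF, 0 °C), to the mixed peroxyketal methyl (2E,6R)-6-[(2-methoxypropan-2-yl)peroxy]-6-[(2S,5R)-5-[(7Z,9E)-tetradeca-7,9,13-trienyl]oxolan-2-yl]hex-2-enoate F1. Aqueous acetic acid in THF would then unmask 23, now isolated, which is closed to 24 with Et2NH in CF3CH2OH as in the route. This separates substitution from cyclisation and removes free H2O2 from the substitution step.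

**Step 11 (Z‑selective Wittig reaction).** The likely failure is consumption of the ylide by conjugate addition to the enoate of a second molecule or by deprotonation at C4, and erosion of Z selectivity if the betaine equilibrates. Fallback, from 14 and returning at 20, with the polarity reversed and the Z‑alkene made without a basic carbon nucleophile on the large fragment:
- 14 with NaI in acetone would give methyl (2E,6S)-6-(tert-butyldimethylsilyloxy)-6-[(2S,5R)-5-(7-iodoheptyl)oxolan-2-yl]hex-2-enoate F2.
- Ganem oxidation (Me3NO, DMSO, rt) would give methyl (2E,6S)-6-(tert-butyldimethylsilyloxy)-6-[(2S,5R)-5-(7-oxoheptyl)oxolan-2-yl]hex-2-enoate F3.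
- Stork–Zhao olefination (Ph3P=CHI from [Ph3PCH2I]I and NaN(SiMe3)2, THF/DMPU, −78 °C) would give methyl (2E,6S)-6-(tert-butyldimethylsilyloxy)-6-[(2S,5R)-5-[(7Z)-8-iodooct-7-enyl]oxolan-2-yl]hex-2-enoate F4.
- Suzuki–Miyaura coupling (Pd(PPh3)4, zerovalent palladium, aq. K3PO4, THF, rt) with 2-[(1E)-hexa-1,5-dienyl]-4,4,5,5-tetramethyl-1,3,2-dioxaborolane F5 would give 20 with retention of both alkene geometries. F5 would be made from hex‑1‑en‑5‑yne and pinacolborane with Cp2Zr(H)Cl as catalyst.

**Step 3 (key step).** The likely failure is opening by bromide instead of carbon (halohydrin formation), oligomerisation when alkoxide 5 attacks unreacted epoxide, and loss of material in handling a volatile, water‑soluble bis‑electrophile. Fallback, from 1 and returning at 6: the same C4–C5 and C8–C9 bonds would be made by copper‑catalysed displacement of both primary tosylates of 1 with 4 (Li2CuCl4 cat., THF, −20 °C to rt), giving (4S,5S)-4,5-di(but-3-enyl)-2,2-dimethyl-1,3-dioxolane F6. Acid hydrolysis (TsOH·H2O, MeOH/H2O) would then give 6 without any free epoxide or alkoxide intermediate.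

**Step 15 (saponification).** The likely failure is base‑induced retro‑addition with epimerisation at C3, or Kornblum–DeLaMare‑type cleavage of the O–O bond, because hydroxide can remove the C2 protons or the protons on C3 and C6. Fallback, from 24 and returning at 25: enzymatic hydrolysis with pig liver esterase in pH 7 phosphate buffer with a little acetone, which avoids hydroxide altogether and makes no compound outside the list (F0).

## Further compounds

F1 | step 14 | methyl (2E,6R)-6-[(2-methoxypropan-2-yl)peroxy]-6-[(2S,5R)-5-[(7Z,9E)-tetradeca-7,9,13-trienyl]oxolan-2-yl]hex-2-enoate | C=CCC/C=C/C=C\CCCCCC[C@@H]1CC[C@@H]([C@H](OOC(C)(C)OC)CC/C=C/C(=O)OC)O1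
F2 | step 11 | methyl (2E,6S)-6-(tert-butyldimethylsilyloxy)-6-[(2S,5R)-5-(7-iodoheptyl)oxolan-2-yl]hex-2-enoate | ICCCCCCC[C@@H]1CC[C@@H]([C@@H](O[Si](C)(C)C(C)(C)C)CC/C=C/C(=O)OC)O1
F3 | step 11 | methyl (2E,6S)-6-(tert-butyldimethylsilyloxy)-6-[(2S,5R)-5-(7-oxoheptyl)oxolan-2-yl]hex-2-enoate | O=CCCCCCC[C@@H]1CC[C@@H]([C@@H](O[Si](C)(C)C(C)(C)C)CC/C=C/C(=O)OC)O1
F4 | step 11 | methyl (2E,6S)-6-(tert-butyldimethylsilyloxy)-6-[(2S,5R)-5-[(7Z)-8-iodooct-7-enyl]oxolan-2-yl]hex-2-enoate | I/C=C\CCCCCC[C@@H]1CC[C@@H]([C@@H](O[Si](C)(C)C(C)(C)C)CC/C=C/C(=O)OC)O1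
F5 | step 11 | 2-[(1E)-hexa-1,5-dienyl]-4,4,5,5-tetramethyl-1,3,2-dioxaborolane | C=CCC/C=C/B1OC(C)(C)C(C)(C)O1
F6 | step 3 | (4S,5S)-4,5-di(but-3-enyl)-2,2-dimethyl-1,3-dioxolane | C=CCC[C@@H]1OC(C)(C)O[C@H]1CCC=C
F0 | step 15 | none | none
A1 | alternative 1 | (3R,6R)-3-[2-(tert-butyldiphenylsilyloxy)ethyl]-6-[(2S,5R)-5-[7-(tert-butyldimethylsilyloxy)heptyl]oxolan-2-yl]-1,2-dioxane | CC(C)(C)[Si](C)(C)OCCCCCCC[C@@H]1CC[C@@H]([C@H]2CC[C@H](CCO[Si](c3ccccc3)(c3ccccc3)C(C)(C)C)OO2)O1
A2 | alternative 1 | (3R,6S,7S,10S)-17-(tert-butyldimethylsilyloxy)-1-(tert-butyldiphenylsilyloxy)-6,7-epoxy-3-hydroperoxyheptadecan-10-yl methanesulfonate | CC(C)(C)[Si](C)(C)OCCCCCCC[C@H](OS(C)(=O)=O)CC[C@@H]1O[C@H]1CC[C@@H](OO)CCO[Si](c1ccccc1)(c1ccccc1)C(C)(C)C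
A3 | alternative 2 | methyl (2E,6S)-6-hydroxy-6-[(2S,5R)-5-[(7Z,9E)-tetradeca-7,9,13-trienyl]oxolan-2-yl]hex-2-enoate | C=CCC/C=C/C=C\CCCCCC[C@@H]1CC[C@@H]([C@@H](O)CC/C=C/C(=O)OC)O1
A4 | alternative 2 | methyl (2E,6E,10R,17Z,19E)-10-hydroxytetracosa-2,6,17,19,23-pentaenoate | C=CCC/C=C/C=C\CCCCCC[C@@H](O)CC/C=C/CC/C=C/C(=O)OC
A5 | alternative 3 | (2R,5S)-2-allyl-5-[(1S)-4-(tert-butyldiphenylsilyloxy)-1-(4-methoxybenzyloxy)butyl]oxolan-3-one | C=CC[C@@H]1C(=O)C[C@@H]([C@@H](OCc2ccc(OC)cc2)CCCO[Si](c2ccccc2)(c2ccccc2)C(C)(C)C)O1
A6 | alternative 3 | (4S,5S)-4-(allyloxy)-8-(tert-butyldiphenylsilyloxy)-1-diazo-5-(4-methoxybenzyloxy)octan-2-one | [N-]=[N+]=CC(=O)C[C@H](OCC=C)[C@@H](OCc1ccc(OC)cc1)CCCO[Si](c1ccccc1)(c1ccccc1)C(C)(C)C
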